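**Retrosynthetic overview**
1. Agecorynin G ⇒ open ring C (the pyranone) at the O1–C2 bond ⇒ an (E)-2'-hydroxychalcone. In the forward direction this C–O bond is closed last, by iodine/DMSO oxidative oxa-cyclisation.
2. Chalcone ⇒ Claisen–Schmidt union of purchased 6'-hydroxy-2',3',4'-trimethoxyacetophenone (ring A) with 3-hydroxy-2,4,5-trimethoxybenzaldehyde (ring B).
3. Ring B aldehyde ⇒ cut the phenolic C3–O bond ⇒ purchased 2,4,5-trimethoxybenzaldehyde. Forward, this is a new one-flask C–H hydroxylation between the two flanking methoxy groups, with the aldehyde masked in situ.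
4. Ring order: rings A and B are bought as intact benzenes; ring C is the only ring formed, in the final step.

Assumption: agecorynin G has no stereocentre or other stereo-element (the SMILES carries none), so it is achiral and "single enantiomer" calls for no stereocontrol.

**Route**

Step 1
Reactants: 1 2,4,5-trimethoxybenzaldehyde
Product: 5 3-hydroxy-2,4,5-trimethoxybenzaldehyde, via lithium amino alkoxide 2 (not isolated), via aryllithium 3 (not isolated), via aryl borate 4 (not isolated)
Conditions: lithium 4-methylpiperazin-1-ide (N-methylpiperazine + n-BuLi), THF, −20 °C; n-BuLi, TMEDA, −20 → 0 °C; B(OMe)3, −78 °C → rt; 30% H2O2, 0 °C; 1 M HCl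
Reagents that add atoms: hydrogen peroxide, OO
Why: Proposed new method: a one-flask C–H hydroxylation of an electron-rich benzaldehyde meta to the formyl group, in which the aldehyde is masked as the lithium α-amino alkoxide 2 (inert to n-BuLi), n-BuLi/TMEDA removes C3–H, the only proton flanked by two methoxy groups (the cooperative OMe/OMe site, as in 1,2,4,5-tetramethoxybenzene and 3,5-dimethoxybenzyl alkoxides, expected to beat C6–H next to the bulky, weakly directing anionic carbinolate), B(OMe)3 traps the aryllithium, and alkaline H2O2 triggers the boron-to-oxygen 1,2-aryl shift that forms the C3–O bond before acid work-up releases the aldehyde; the closest known reaction types are Comins α-amino alkoxide-directed lithiation and directed ortho-metalation/borylation/oxidation, neither shown for hydroxylating a 2,4,5-trialkoxybenzaldehyde remote from the masked formyl group; no stereocentre is present in the product.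

Step 2
Reactants: 5 3-hydroxy-2,4,5-trimethoxybenzaldehyde; 6 1-(6-hydroxy-2,3,4-trimethoxyphenyl)ethan-1-one
Product: 7 (E)-1-(6-hydroxy-2,3,4-trimethoxyphenyl)-3-(3-hydroxy-2,4,5-trimethoxyphenyl)prop-2-en-1-one
Conditions: KOH (50% aq.), EtOH, N2, rt, 48 h; 2 M HCl
Reagents that add atoms: none
Why: Claisen–Schmidt (crossed aldol) condensation, in which the enolate of the methyl ketone adds to the non-enolisable aldehyde and E1cB dehydration gives the thermodynamically favoured (E)-enone; the ring B phenoxide is meta to the formyl group and so does not switch the aldehyde off by conjugation; no stereocentre is formed.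

Step 3
Reactants: 7 (E)-1-(6-hydroxy-2,3,4-trimethoxyphenyl)-3-(3-hydroxy-2,4,5-trimethoxyphenyl)prop-2-en-1-one
Product: 9 agecorynin G (3'-hydroxy-5,6,7,2',4',5'-hexamethoxyflavone), via racemic flavanone 8 (not isolated)
Conditions: I2 (10 mol%), DMSO, 130 °C, 2 h
Reagents that add atoms: none
Why: Iodine-catalysed oxidative cyclisation in DMSO, in which 6-endo oxa-Michael addition of the 2'-phenol closes the pyranone C–O bond (flavanone 8), enol iodination at C3 and loss of HI give the flavone, and DMSO re-oxidises HI to I2; free phenols and aryl methyl ethers are normally tolerated, and the C2 stereocentre of 8 is erased on dehydrogenation, so the target is achiral.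

**Compound list**
1 | 2,4,5-trimethoxybenzaldehyde | COc1cc(OC)c(OC)cc1C=O | starting material
2 | lithium (4-methylpiperazin-1-yl)(2,4,5-trimethoxyphenyl)methanolate (racemic at the carbinol carbon) | COc1cc(OC)c(OC)cc1C([O-])N1CCN(C)CC1.[Li+] | intermediate
3 | lithium (3-lithio-2,4,5-trimethoxyphenyl)(4-methylpiperazin-1-yl)methanolate (racemic) | COc1cc(C([O-])N2CCN(C)CC2)c(OC)c([Li])c1OC.[Li+] | intermediate
4 | dilithium [2,4,5-trimethoxy-3-(trimethoxyboranuidyl)phenyl](4-methylpiperazin-1-yl)methanolate (racemic) | COc1cc(C([O-])N2CCN(C)CC2)c(OC)c([B-](OC)(OC)OC)c1OC.[Li+].[Li+] | intermediate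
5 | 3-hydroxy-2,4,5-trimethoxybenzaldehyde | COc1cc(C=O)c(OC)c(O)c1OC | intermediate
6 | 1-(6-hydroxy-2,3,4-trimethoxyphenyl)ethan-1-one (6'-hydroxy-2',3',4'-trimethoxyacetophenone) | CC(=O)c1c(O)cc(OC)c(OC)c1OC | starting material
7 | (E)-1-(6-hydroxy-2,3,4-trimethoxyphenyl)-3-(3-hydroxy-2,4,5-trimethoxyphenyl)prop-2-en-1-one | COc1cc(/C=C/C(=O)c2c(O)cc(OC)c(OC)c2OC)c(OC)c(O)c1OC | intermediate
8 | 2-(3-hydroxy-2,4,5-trimethoxyphenyl)-5,6,7-trimethoxychroman-4-one (racemic flavanone) | COc1cc(C2CC(=O)c3c(OC)c(OC)c(OC)cc3O2)c(OC)c(O)c1OC | intermediate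
9 | agecorynin G, 2-(3-hydroxy-2,4,5-trimethoxyphenyl)-5,6,7-trimethoxy-4H-chromen-4-one (achiral) | COc1cc(-c2cc(=O)c3c(OC)c(OC)c(OC)cc3o2)c(OC)c(O)c1OC | target

**Totals**
Total step count: 3. Longest linear sequence: 3 steps (1 → 5 → 7 → 9).

**Steps most likely to fail, with fallbacks**

Step 1 (the proposed new step) carries the most risk. The risks are competing lithiation at C6, incomplete masking of the formyl group, and Dakin-type attack of peroxide on the aldehyde once water unmasks it. Keep the oxidation at 0 °C with short contact, and destroy excess peroxide with sulfite before acidifying. The fallback uses known chemistry only and forms the ring B C–O bond before the formyl group is introduced. It sets out from compound 6, which is kept, and pairs it with a ring B partner made from purchased 1,2,4-trimethoxybenzene F1 in place of compound 1. n-BuLi in THF (0 °C → rt) lithiates F1 at C3 between two methoxy groups, and B(OMe)3 followed by H2O2/AcOH gives 2,3,6-trimethoxyphenol F2. Ac2O/pyridine gives 2,3,6-trimethoxyphenyl acetate F3. Rieche formylation (Cl2CHOMe, TiCl4, CH2Cl2, −78 → 0 °C) enters para to the 2-methoxy and ortho to the 6-methoxy group, because the acetoxy group is a far weaker donor, and gives 3-acetoxy-2,4,5-trimethoxybenzaldehyde F4. F4 and compound 6 under the KOH/EtOH conditions of step 2 lose the acetate in the same flask, and the fallback comes back to the route at compound 7.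

Step 3 is the next most exposed. The risks are iodination or oxidation of the electron-rich ring B phenol, whose para position is free, and HI-induced loss of the 5-O-methyl group. The fallback is an iodine-free, staged closure that sets out from compound 7 and comes back at compound 9. NaOAc in refluxing EtOH closes the C–O bond to give flavanone 8, now isolated. Pd(OCOCF3)2 (10 mol%) in DMSO under O2 (1 atm, 100 °C) then dehydrogenates it through a divalent palladium enolate and β-hydride elimination. This fallback makes no compound outside the list (none F0).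

Step 2 is the third. The risks are slow condensation, because the aldehyde reacts as its phenoxide, and air oxidation of the 2,6-dimethoxyphenoxide during 48 h in base. The fallback carries the phenol as a benzyl ether; it sets out from compound 5 and comes back at compound 9. BnBr, K2CO3, DMF gives 3-(benzyloxy)-2,4,5-trimethoxybenzaldehyde F5. KOH/EtOH condensation with compound 6 gives the O-benzyl chalcone (E)-3-[3-(benzyloxy)-2,4,5-trimethoxyphenyl]-1-(6-hydroxy-2,3,4-trimethoxyphenyl)prop-2-en-1-one F6. I2/DMSO as in step 3 gives the O-benzyl flavone 2-[3-(benzyloxy)-2,4,5-trimethoxyphenyl]-5,6,7-trimethoxy-4H-chromen-4-one F7. H2 (1 atm), 10% Pd/C, EtOAc/MeOH, rt then removes the benzyl group to give compound 9.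

**Further compounds**
F1 | step 1 | 1,2,4-trimethoxybenzene | COc1ccc(OC)c(OC)c1
F2 | step 1 | 2,3,6-trimethoxyphenol | COc1ccc(OC)c(OC)c1O
F3 | step 1 | 2,3,6-trimethoxyphenyl acetate | COc1ccc(OC)c(OC)c1OC(C)=O
F4 | step 1 | 3-acetoxy-2,4,5-trimethoxybenzaldehyde | COc1cc(C=O)c(OC)c(OC(C)=O)c1OC
F5 | step 2 | 3-(benzyloxy)-2,4,5-trimethoxybenzaldehyde | COc1cc(C=O)c(OC)c(OCc2ccccc2)c1OC
F6 | step 2 | (E)-3-[3-(benzyloxy)-2,4,5-trimethoxyphenyl]-1-(6-hydroxy-2,3,4-trimethoxyphenyl)prop-2-en-1-one | COc1cc(/C=C/C(=O)c2c(O)cc(OC)c(OC)c2OC)c(OC)c(OCc2ccccc2)c1OC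
F7 | step 2 | 2-[3-(benzyloxy)-2,4,5-trimethoxyphenyl]-5,6,7-trimethoxy-4H-chromen-4-one | COc1cc(-c2cc(=O)c3c(OC)c(OC)c(OC)cc3o2)c(OC)c(OCc2ccccc2)c1OC
F0 | step 3 | none | none
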